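**Plan**

- The acetonide and the three benzyl ethers come off last. Ring C of the flavanone is then cut at O1–C8a and C4–C4a, leaving an aryne of ring A and an (S)-β-hydroxy ester that carries ring B and the side chain.
- This cut is possible because ring C is fused to ring A through two adjacent aromatic carbons, C8a (bearing O1) and C4a (bearing the C4 ketone), with the 5-oxygen next to C4a. That is the pattern a 3-alkoxyaryne produces when it takes an alkoxide at one carbon and an acyl group at the other.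
- The hydroxy ester is cut at C3–C4 (crossed Claisen with methyl acetate) and at C7″–C8″ of the side chain (aldol of an aryloxyacetyl imide with 4-benzyloxybenzaldehyde), back to methyl syringate.
- Forward: the side chain is joined to ring B and masked as a dioxane (steps 1–6), the chain is grown to the β-hydroxy ester (7–8), the aryne precursor is made (9–10), ring C is closed onto ring A (11), and the product is deprotected (12–13).
- Stereochemistry: C7″ and C8″ (threo, R,R) come from an Evans syn-aldol with (S)-4-benzyl-2-oxazolidinone. C2 (S) comes from asymmetric transfer hydrogenation of the β-keto ester and survives the annulation because its C–O bond is never broken.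

Key step: step 11

Numbering: flavanone numbering (O1 to C8a) for rings A and C; C7″ is the benzylic carbinol carbon of the side chain, C8″ the aryloxy-bearing carbon, C9″ the CH2OH carbon.

Assumption: 3,5-bis(benzyloxy)phenol, the dibenzyl ether of phloroglucinol, is taken as a purchasable compound.

**Route**

Step 1
Reactants: 1 methyl syringate (methyl 4-hydroxy-3,5-dimethoxybenzoate)
Product: 2 tert-butyl 2-[2,6-dimethoxy-4-(methoxycarbonyl)phenoxy]acetate
Conditions: BrCH2CO2t-Bu, K2CO3, DMF, 50 °C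
Reagents that add atoms: tert-butyl bromoacetate, CC(C)(C)OC(=O)CBr
Why: Williamson ether synthesis, in which the phenoxide of 1 displaces bromide from the α-bromo ester by SN2 while the benzoate, having no α-hydrogen, stays inert.

Step 2
Reactants: 2 tert-butyl 2-[2,6-dimethoxy-4-(methoxycarbonyl)phenoxy]acetate
Product: 3 2-[2,6-dimethoxy-4-(methoxycarbonyl)phenoxy]acetic acid
Conditions: CF3CO2H, CH2Cl2, rt
Reagents that add atoms: none
Why: Acidolysis of the tert-butyl ester through the tert-butyl cation frees the acid and leaves the methyl benzoate and the aryl ethers untouched.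

Step 3
Reactants: 3 2-[2,6-dimethoxy-4-(methoxycarbonyl)phenoxy]acetic acid; 4 (S)-4-benzyl-2-oxazolidinone
Product: 6 methyl 4-{2-[(4S)-4-benzyl-2-oxo-1,3-oxazolidin-3-yl]-2-oxoethoxy}-3,5-dimethoxybenzoate, via mixed pivalic anhydride 5 (not isolated)
Conditions: t-BuCOCl, Et3N, THF, −20 °C; then 4, LiCl, −20 °C → rt
Reagents that add atoms: none
Why: N-acylation of the oxazolidinone through a mixed anhydride should occur at the unhindered aryloxyacetyl carbonyl and not at the pivaloyl carbonyl, and no stereocentre is involved.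

Step 4
Reactants: 6 methyl 4-{2-[(4S)-4-benzyl-2-oxo-1,3-oxazolidin-3-yl]-2-oxoethoxy}-3,5-dimethoxybenzoate; 7 4-benzyloxybenzaldehyde
Product: 9 methyl 4-{[(1R,2S)-1-[4-(benzyloxy)phenyl]-3-[(4S)-4-benzyl-2-oxo-1,3-oxazolidin-3-yl]-1-hydroxy-3-oxopropan-2-yl]oxy}-3,5-dimethoxybenzoate, via dibutylboron Z-enolate 8 (not isolated)
Conditions: Bu2BOTf, i-Pr2NEt, CH2Cl2, −78 → 0 °C; 7, −78 → 0 °C; pH 7 buffer, MeOH, 30% H2O2, 0 °C
Reagents that add atoms: none
Why: Evans syn-aldol reaction, in which the Z boron enolate adds to the aldehyde through a closed chair transition state on the face away from the benzyl group of the auxiliary, so C8″ and C7″ should form syn (threo) with the absolute sense that becomes (7″R,8″R) once the acyl carbon is reduced.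

Step 5
Reactants: 9 methyl 4-{[(1R,2S)-1-[4-(benzyloxy)phenyl]-3-[(4S)-4-benzyl-2-oxo-1,3-oxazolidin-3-yl]-1-hydroxy-3-oxopropan-2-yl]oxy}-3,5-dimethoxybenzoate
Product: 10 methyl 4-{[(1R,2R)-1-[4-(benzyloxy)phenyl]-1,3-dihydroxypropan-2-yl]oxy}-3,5-dimethoxybenzoate
Conditions: NaBH4, THF/H2O (4:1), 0 °C → rt
Reagents that add atoms: none
Why: Reductive removal of the auxiliary, in which NaBH4 in wet THF reduces the activated exocyclic imide carbonyl to the primary alcohol and should leave the electron-rich methyl benzoate and both stereocentres unchanged.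

Step 6
Reactants: 10 methyl 4-{[(1R,2R)-1-[4-(benzyloxy)phenyl]-1,3-dihydroxypropan-2-yl]oxy}-3,5-dimethoxybenzoate
Product: 11 methyl 4-{[(4R,5R)-4-[4-(benzyloxy)phenyl]-2,2-dimethyl-1,3-dioxan-5-yl]oxy}-3,5-dimethoxybenzoate
Conditions: Me2C(OMe)2, PPTS (cat.), acetone, rt
Reagents that add atoms: 2,2-dimethoxypropane, COC(C)(C)OC
Why: Acetal exchange closes a 1,3-dioxane on the 1,3-diol, which masks both hydroxyls against the strong bases and the aryne to come and offers the H4–H5 ring coupling as a check of the threo arrangement.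

Step 7
Reactants: 11 methyl 4-{[(4R,5R)-4-[4-(benzyloxy)phenyl]-2,2-dimethyl-1,3-dioxan-5-yl]oxy}-3,5-dimethoxybenzoate
Product: 12 methyl 3-(4-{[(4R,5R)-4-[4-(benzyloxy)phenyl]-2,2-dimethyl-1,3-dioxan-5-yl]oxy}-3,5-dimethoxyphenyl)-3-oxopropanoate
Conditions: MeOAc, LiN(SiMe3)2 (3.5 equiv), THF, −78 °C; then 11, −78 → 0 °C; aq. NH4Cl
Reagents that add atoms: methyl acetate, CC(=O)OC
Why: Crossed Claisen condensation, in which the lithium enolate of methyl acetate acylates the non-enolisable benzoate and deprotonation of the β-keto ester by the excess base drives the reaction forward.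

Step 8
Reactants: 12 methyl 3-(4-{[(4R,5R)-4-[4-(benzyloxy)phenyl]-2,2-dimethyl-1,3-dioxan-5-yl]oxy}-3,5-dimethoxyphenyl)-3-oxopropanoate
Product: 13 methyl (3S)-3-(4-{[(4R,5R)-4-[4-(benzyloxy)phenyl]-2,2-dimethyl-1,3-dioxan-5-yl]oxy}-3,5-dimethoxyphenyl)-3-hydroxypropanoate
Conditions: RuCl[(S,S)-TsDPEN](p-cymene) (1 mol %), HCO2H/Et3N (5:2), EtOAc, 30 °C
Reagents that add atoms: none
Why: Noyori-type asymmetric transfer hydrogenation, in which the aryl ketone is reduced through the six-membered Ru–H/N–H transition state with the aryl ring under the cymene ligand, so the (S,S) ligand should give the (S)-carbinol (the future C2) in the same sense as for acetophenone-type ketones, under catalyst control and independent of the remote dioxane centres.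

Step 9
Reactants: 14 3,5-bis(benzyloxy)phenol
Product: 15 2-bromo-3,5-bis(benzyloxy)phenol
Conditions: NBS (1.0 equiv), CH2Cl2, −78 °C
Reagents that add atoms: N-bromosuccinimide, O=C1CCC(=O)N1Br
Why: Electrophilic aromatic bromination, in which all three free ring positions are activated but the one between the two benzyloxy groups is the most hindered, so one equivalent of NBS at low temperature should brominate beside the free hydroxyl.

Step 10
Reactants: 15 2-bromo-3,5-bis(benzyloxy)phenol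
Product: 18 3,5-bis(benzyloxy)-2-(trimethylsilyl)phenyl trifluoromethanesulfonate, via aryl trimethylsilyl ether 16 (not isolated), via lithium silylphenolate 17 (not isolated)
Conditions: (Me3Si)2NH, THF, 65 °C, then evaporation; n-BuLi, THF, −78 °C; Tf2O, −78 → 0 °C
Reagents that add atoms: hexamethyldisilazane, C[Si](C)(C)N[Si](C)(C)C; triflic anhydride, O=S(=O)(OS(=O)(=O)C(F)(F)F)C(F)(F)F
Why: O-silylation, bromine–lithium exchange, retro-Brook O→C silyl shift and O-triflation of the resulting phenolate, where the exchange is far faster than benzylic deprotonation at −78 °C and the silyl group lands on the carbon that bore bromine.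

Step 11
Reactants: 13 methyl (3S)-3-(4-{[(4R,5R)-4-[4-(benzyloxy)phenyl]-2,2-dimethyl-1,3-dioxan-5-yl]oxy}-3,5-dimethoxyphenyl)-3-hydroxypropanoate; 18 3,5-bis(benzyloxy)-2-(trimethylsilyl)phenyl trifluoromethanesulfonate
Product: 22 (2S)-5,7-bis(benzyloxy)-2-(4-{[(4R,5R)-4-[4-(benzyloxy)phenyl]-2,2-dimethyl-1,3-dioxan-5-yl]oxy}-3,5-dimethoxyphenyl)chroman-4-one, via potassium alkoxide 19 (not isolated), via 3,5-bis(benzyloxy)benzyne 20 (not isolated), via C4a aryl anion 21 (not isolated)
Conditions: KN(SiMe3)2 (1.0 equiv), THF, −78 °C; 18 (1.5 equiv), CsF, 18-crown-6, −78 → 0 °C; AcOH, −20 °C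
Reagents that add atoms: none
Why: Proposed new method: fluoride removes the silyl group of 18 and triflate departs to give aryne 20; alkoxide 19 adds to the aryne carbon remote from the 3-benzyloxy group to form O1–C8a, and the aryl anion 21 left at C4a attacks the methyl ester and expels methoxide to form C4–C4a. The closest known reaction types are the fluoride-triggered annulation of arynes with salicylate esters to xanthones, the O-arylation of alcohols by arynes and the Parham cyclisation of 3-(2-lithioaryloxy)propanoates to chroman-4-ones; an aliphatic alkoxide of a β-hydroxy ester has not been used this way. Ring C closes by 6-exo-trig attack of the aryl anion on the ester carbonyl. No stereocentre is created, and since the C–O bond at the carbinol carbon of 13 is never broken, its (S) configuration becomes C2 of 22 unchanged. The required regiochemistry (oxygen at C8a, acyl at C4a) is secured by the benzyloxy group beside the triple bond, which polarises the aryne so that nucleophiles add at the distal carbon and the negative charge develops ortho to oxygen. Pre-forming the alkoxide in an aprotic medium removes the hydroxyl proton that would quench 21, the low temperature holds back retro-aldol cleavage and β-elimination, and the excess of 18 consumes the released methoxide, which could otherwise open ring C to the chalcone and scramble C2.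

Step 12
Reactants: 22 (2S)-5,7-bis(benzyloxy)-2-(4-{[(4R,5R)-4-[4-(benzyloxy)phenyl]-2,2-dimethyl-1,3-dioxan-5-yl]oxy}-3,5-dimethoxyphenyl)chroman-4-one
Product: 23 (2S)-5,7-bis(benzyloxy)-2-(4-{[(1R,2R)-1-[4-(benzyloxy)phenyl]-1,3-dihydroxypropan-2-yl]oxy}-3,5-dimethoxyphenyl)chroman-4-one
Conditions: AcOH/THF/H2O (4:1:1), 40 °C
Reagents that add atoms: none
Why: Acid-catalysed hydrolysis of the isopropylidene ketal, in a mild medium that should leave the flavanone and the benzyl ethers intact and keep the benzylic C7″–O bond from ionising.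

Step 13
Reactants: 23 (2S)-5,7-bis(benzyloxy)-2-(4-{[(1R,2R)-1-[4-(benzyloxy)phenyl]-1,3-dihydroxypropan-2-yl]oxy}-3,5-dimethoxyphenyl)chroman-4-one
Product: 24 (2S)-5,7-dihydroxy-2-(4-{[(1R,2R)-1,3-dihydroxy-1-(4-hydroxyphenyl)propan-2-yl]oxy}-3,5-dimethoxyphenyl)chroman-4-one (CNP0263993.1)
Conditions: H2 (1 atm), Pd/C (10% palladium on carbon), EtOAc/MeOH, rt
Reagents that add atoms: none
Why: Catalytic hydrogenolysis of the three aryl benzyl ethers, which at 1 atm in a neutral solvent should be much faster than cleavage of the secondary benzylic alcohol or the C2–O1 bond or reduction of the ketone, so the reaction is stopped after three equivalents of hydrogen.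

**Compound list**

1 | methyl syringate (methyl 4-hydroxy-3,5-dimethoxybenzoate) | COC(=O)c1cc(OC)c(O)c(OC)c1 | starting material
2 | tert-butyl 2-[2,6-dimethoxy-4-(methoxycarbonyl)phenoxy]acetate | COC(=O)c1cc(OC)c(OCC(=O)OC(C)(C)C)c(OC)c1 | intermediate
3 | 2-[2,6-dimethoxy-4-(methoxycarbonyl)phenoxy]acetic acid | COC(=O)c1cc(OC)c(OCC(=O)O)c(OC)c1 | intermediate
4 | (S)-4-benzyl-2-oxazolidinone | O=C1N[C@@H](Cc2ccccc2)CO1 | starting material
5 | mixed anhydride of 3 with pivalic acid (not isolated) | COC(=O)c1cc(OC)c(OCC(=O)OC(=O)C(C)(C)C)c(OC)c1 | intermediate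
6 | methyl 4-{2-[(4S)-4-benzyl-2-oxo-1,3-oxazolidin-3-yl]-2-oxoethoxy}-3,5-dimethoxybenzoate | COC(=O)c1cc(OC)c(OCC(=O)N2[C@@H](Cc3ccccc3)COC2=O)c(OC)c1 | intermediate
7 | 4-benzyloxybenzaldehyde | O=Cc1ccc(OCc2ccccc2)cc1 | starting material
8 | dibutylboron (Z)-enolate of 6, boryloxy and aryloxy groups cis on the enol double bond (not isolated) | CCCCB(CCCC)O/C(=C\Oc1c(OC)cc(C(=O)OC)cc1OC)N1[C@@H](Cc2ccccc2)COC1=O | intermediate
9 | methyl 4-{[(1R,2S)-1-[4-(benzyloxy)phenyl]-3-[(4S)-4-benzyl-2-oxo-1,3-oxazolidin-3-yl]-1-hydroxy-3-oxopropan-2-yl]oxy}-3,5-dimethoxybenzoate | COC(=O)c1cc(OC)c(O[C@H](C(=O)N2[C@@H](Cc3ccccc3)COC2=O)[C@H](O)c2ccc(OCc3ccccc3)cc2)c(OC)c1 | intermediate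
10 | methyl 4-{[(1R,2R)-1-[4-(benzyloxy)phenyl]-1,3-dihydroxypropan-2-yl]oxy}-3,5-dimethoxybenzoate | COC(=O)c1cc(OC)c(O[C@H](CO)[C@H](O)c2ccc(OCc3ccccc3)cc2)c(OC)c1 | intermediate
11 | methyl 4-{[(4R,5R)-4-[4-(benzyloxy)phenyl]-2,2-dimethyl-1,3-dioxan-5-yl]oxy}-3,5-dimethoxybenzoate | COC(=O)c1cc(OC)c(O[C@@H]2COC(C)(C)O[C@@H]2c2ccc(OCc3ccccc3)cc2)c(OC)c1 | intermediate
12 | methyl 3-(4-{[(4R,5R)-4-[4-(benzyloxy)phenyl]-2,2-dimethyl-1,3-dioxan-5-yl]oxy}-3,5-dimethoxyphenyl)-3-oxopropanoate | COC(=O)CC(=O)c1cc(OC)c(O[C@@H]2COC(C)(C)O[C@@H]2c2ccc(OCc3ccccc3)cc2)c(OC)c1 | intermediate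
13 | methyl (3S)-3-(4-{[(4R,5R)-4-[4-(benzyloxy)phenyl]-2,2-dimethyl-1,3-dioxan-5-yl]oxy}-3,5-dimethoxyphenyl)-3-hydroxypropanoate | COC(=O)C[C@H](O)c1cc(OC)c(O[C@@H]2COC(C)(C)O[C@@H]2c2ccc(OCc3ccccc3)cc2)c(OC)c1 | intermediate
14 | 3,5-bis(benzyloxy)phenol | Oc1cc(OCc2ccccc2)cc(OCc2ccccc2)c1 | starting material
15 | 2-bromo-3,5-bis(benzyloxy)phenol | Oc1cc(OCc2ccccc2)cc(OCc2ccccc2)c1Br | intermediate
16 | [2-bromo-3,5-bis(benzyloxy)phenoxy]trimethylsilane (not isolated) | C[Si](C)(C)Oc1cc(OCc2ccccc2)cc(OCc2ccccc2)c1Br | intermediate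
17 | lithium 3,5-bis(benzyloxy)-2-(trimethylsilyl)phenolate (not isolated) | [Li+].[O-]c1cc(OCc2ccccc2)cc(OCc2ccccc2)c1[Si](C)(C)C | intermediate
18 | 3,5-bis(benzyloxy)-2-(trimethylsilyl)phenyl trifluoromethanesulfonate | C[Si](C)(C)c1c(OCc2ccccc2)cc(OCc2ccccc2)cc1OS(=O)(=O)C(F)(F)F | intermediate
19 | potassium alkoxide of 13 (not isolated) | COC(=O)C[C@H]([O-])c1cc(OC)c(O[C@@H]2COC(C)(C)O[C@@H]2c2ccc(OCc3ccccc3)cc2)c(OC)c1.[K+] | intermediate
20 | 3,5-bis(benzyloxy)benzyne, triple bond between the former triflate and silyl carbons (not isolated) | C1#CC(OCc2ccccc2)=CC(OCc2ccccc2)=C1 | intermediate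
21 | potassium aryl anion from addition of 19 to 20: methyl (3S)-3-[3,5-bis(benzyloxy)-2-potassiophenoxy]-3-(4-{[(4R,5R)-4-[4-(benzyloxy)phenyl]-2,2-dimethyl-1,3-dioxan-5-yl]oxy}-3,5-dimethoxyphenyl)propanoate (not isolated) | COC(=O)C[C@H](Oc1cc(OCc2ccccc2)cc(OCc2ccccc2)[c-]1)c1cc(OC)c(O[C@@H]2COC(C)(C)O[C@@H]2c2ccc(OCc3ccccc3)cc2)c(OC)c1.[K+] | intermediate
22 | (2S)-5,7-bis(benzyloxy)-2-(4-{[(4R,5R)-4-[4-(benzyloxy)phenyl]-2,2-dimethyl-1,3-dioxan-5-yl]oxy}-3,5-dimethoxyphenyl)chroman-4-one | COc1cc([C@@H]2CC(=O)c3c(OCc4ccccc4)cc(OCc4ccccc4)cc3O2)cc(OC)c1O[C@@H]1COC(C)(C)O[C@@H]1c1ccc(OCc2ccccc2)cc1 | intermediate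
23 | (2S)-5,7-bis(benzyloxy)-2-(4-{[(1R,2R)-1-[4-(benzyloxy)phenyl]-1,3-dihydroxypropan-2-yl]oxy}-3,5-dimethoxyphenyl)chroman-4-one | COc1cc([C@@H]2CC(=O)c3c(OCc4ccccc4)cc(OCc4ccccc4)cc3O2)cc(OC)c1O[C@H](CO)[C@H](O)c1ccc(OCc2ccccc2)cc1 | intermediate
24 | (2S)-5,7-dihydroxy-2-(4-{[(1R,2R)-1,3-dihydroxy-1-(4-hydroxyphenyl)propan-2-yl]oxy}-3,5-dimethoxyphenyl)chroman-4-one (CNP0263993.1) | COc1cc([C@@H]2CC(=O)c3c(O)cc(O)cc3O2)cc(OC)c1O[C@H](CO)[C@H](O)c1ccc(O)cc1 | target

**Step count**

Total: 13 steps. Longest linear sequence: 11 steps (steps 1–8 and 11–13, from methyl syringate); the aryne precursor (steps 9–10) is a two-step branch.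

**Steps most likely to fail**

1. Step 11 (aryne annulation, the one step beyond known chemistry). Three processes may take over: retro-aldol fragmentation of the potassium alkoxide; proton transfer from the α-methylene to the aryl anion followed by β-elimination of the new aryloxide; and methoxide-induced opening of ring C, which would epimerise C2. The fallback uses known chemistry, sets out from ester 11 and rejoins the route at 22:
   - Reduction with i-Bu2AlH (CH2Cl2, −78 °C) would give the benzylic alcohol F1, and MnO2 (CH2Cl2) would give the aldehyde F2.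
   - Claisen–Schmidt condensation (KOH, EtOH, rt) with 1-[2,4-bis(benzyloxy)-6-hydroxyphenyl]ethan-1-one F3 would give the 2′-hydroxychalcone F4. F3 is made from 2,4,6-trihydroxyacetophenone with BnBr and K2CO3, the chelated hydroxyl staying free.
   - Oxa-Michael ring closure (NaOAc, EtOH, reflux) would give 22 together with the (2R) epimer of 22 F5.
   - In this fallback C2 is not set by a reagent. The two products are diastereomers because of the dioxane centres, so they would be separated by preparative HPLC and F5 returned to the base equilibration.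

2. Step 9 (bromination). Attack at the position between the two benzyloxy groups, or a second bromination, would lower the amount of the needed isomer. The fallback fixes the site by directed ortho-metalation, sets out from phenol 14 and rejoins the route at 18:
   - Isopropyl isocyanate with catalytic Et3N (CH2Cl2) would give 3,5-bis(benzyloxy)phenyl N-isopropylcarbamate F6.
   - N-silylation in the flask (TBSOTf, TMEDA, Et2O) would give the N-silyl carbamate F7.
   - Lithiation between the carbamate and a benzyloxy group (n-BuLi, TMEDA, −78 °C) and quenching with Me3SiCl would give the N,C-disilylated carbamate F8, and acidic work-up would leave the ortho-silyl carbamate F9.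
   - Et2NH and DBU (MeCN, 40 °C) would release 3,5-bis(benzyloxy)-2-(trimethylsilyl)phenol F10, which PhNTf2 would convert in the same flask into 18.

3. Step 7 (crossed Claisen). The deactivated, electron-rich benzoate may be acylated too slowly to compete with self-condensation of the methyl acetate enolate. The fallback replaces the condensation by a Masamune–Brooks malonate acylation, sets out from 11 and rejoins the route at 12:
   - LiOH (THF/MeOH/H2O) would give the benzoic acid F11.
   - Carbonyldiimidazole (THF) would give the acyl imidazolide F12.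
   - KO2CCH2CO2Me, MgCl2 and Et3N (MeCN) would C-acylate the malonate half-ester and give 12 with loss of CO2 in the same operation.

**Further compounds**

F1 | step 11 | (4-{[(4R,5R)-4-[4-(benzyloxy)phenyl]-2,2-dimethyl-1,3-dioxan-5-yl]oxy}-3,5-dimethoxyphenyl)methanol | OCc1cc(OC)c(O[C@@H]2COC(C)(C)O[C@@H]2c2ccc(OCc3ccccc3)cc2)c(OC)c1
F2 | step 11 | 4-{[(4R,5R)-4-[4-(benzyloxy)phenyl]-2,2-dimethyl-1,3-dioxan-5-yl]oxy}-3,5-dimethoxybenzaldehyde | O=Cc1cc(OC)c(O[C@@H]2COC(C)(C)O[C@@H]2c2ccc(OCc3ccccc3)cc2)c(OC)c1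
F3 | step 11 | 1-[2,4-bis(benzyloxy)-6-hydroxyphenyl]ethan-1-one | CC(=O)c1c(O)cc(OCc2ccccc2)cc1OCc1ccccc1
F4 | step 11 | (E)-1-[2,4-bis(benzyloxy)-6-hydroxyphenyl]-3-(4-{[(4R,5R)-4-[4-(benzyloxy)phenyl]-2,2-dimethyl-1,3-dioxan-5-yl]oxy}-3,5-dimethoxyphenyl)prop-2-en-1-one | O=C(/C=C/c1cc(OC)c(O[C@@H]2COC(C)(C)O[C@@H]2c2ccc(OCc3ccccc3)cc2)c(OC)c1)c1c(O)cc(OCc2ccccc2)cc1OCc1ccccc1
F5 | step 11 | (2R)-5,7-bis(benzyloxy)-2-(4-{[(4R,5R)-4-[4-(benzyloxy)phenyl]-2,2-dimethyl-1,3-dioxan-5-yl]oxy}-3,5-dimethoxyphenyl)chroman-4-one | COc1cc([C@H]2CC(=O)c3c(OCc4ccccc4)cc(OCc4ccccc4)cc3O2)cc(OC)c1O[C@@H]1COC(C)(C)O[C@@H]1c1ccc(OCc2ccccc2)cc1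
F6 | step 9 | 3,5-bis(benzyloxy)phenyl N-isopropylcarbamate | CC(C)NC(=O)Oc1cc(OCc2ccccc2)cc(OCc2ccccc2)c1
F7 | step 9 | 3,5-bis(benzyloxy)phenyl N-(tert-butyldimethylsilyl)-N-isopropylcarbamate | CC(C)N(C(=O)Oc1cc(OCc2ccccc2)cc(OCc2ccccc2)c1)[Si](C)(C)C(C)(C)C
F8 | step 9 | 3,5-bis(benzyloxy)-2-(trimethylsilyl)phenyl N-(tert-butyldimethylsilyl)-N-isopropylcarbamate | CC(C)N(C(=O)Oc1cc(OCc2ccccc2)cc(OCc2ccccc2)c1[Si](C)(C)C)[Si](C)(C)C(C)(C)C
F9 | step 9 | 3,5-bis(benzyloxy)-2-(trimethylsilyl)phenyl N-isopropylcarbamate | CC(C)NC(=O)Oc1cc(OCc2ccccc2)cc(OCc2ccccc2)c1[Si](C)(C)C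
F10 | step 9 | 3,5-bis(benzyloxy)-2-(trimethylsilyl)phenol | Oc1cc(OCc2ccccc2)cc(OCc2ccccc2)c1[Si](C)(C)C
F11 | step 7 | 4-{[(4R,5R)-4-[4-(benzyloxy)phenyl]-2,2-dimethyl-1,3-dioxan-5-yl]oxy}-3,5-dimethoxybenzoic acid | OC(=O)c1cc(OC)c(O[C@@H]2COC(C)(C)O[C@@H]2c2ccc(OCc3ccccc3)cc2)c(OC)c1
F12 | step 7 | (4-{[(4R,5R)-4-[4-(benzyloxy)phenyl]-2,2-dimethyl-1,3-dioxan-5-yl]oxy}-3,5-dimethoxyphenyl)(1H-imidazol-1-yl)methanone | O=C(c1cc(OC)c(O[C@@H]2COC(C)(C)O[C@@H]2c2ccc(OCc3ccccc3)cc2)c(OC)c1)n1ccnc1
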